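The data were generated by integration for an exercise, and the scatter is random.

The summer run is the near twin of the new flask: partner, capture agent, both catalysts and added ligand have the same charges, but the new flask holds twice the starting material.

| setting | summer | flask |
|---|---|---|
| starting material | 0.025 M | 0.050 M |
| partner | 0.060 M | 0.0600 M |
| capture agent | 0.015 M | 0.0150 M |
| free catalyst | 1 mM | 1.0 mM |
| second catalyst | 0.50 mM | 0.50 mM |
| added ligand | 1.6 mM | 1.6 mM |
| remark | run made earlier |  |
| time |  | 40 h |

- summer (time / h: trapped intermediate / %, target / %): 1.50: 10.0, 70.8; 3.00: 11.3, 78.0; 5.00: 11.9, 79.1; 6.00: 11.5, 79.6; 8.00: 11.8, 79.3

(each reading ± 0.5 percentage points)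

- what was read earlier has a scatter of 0.5 percentage points, one standard deviation

* ratio of trapped intermediate to target at 4.0 min
* ratio of trapped intermediate to target at 40 h
* which of trapped intermediate and target there is more of at 40 h

In the summer run the readings change by little more than their scatter after 5.00 h, and trapped intermediate over target reads near 0.149. A steady ratio suggests one intermediate shared between two takers, so my own reckoning lets the ratio follow capture agent over partner. The selectivity factor is trapped intermediate made over target made, times mean partner over mean capture agent. The last summer reading gives 0.551 for this partition factor.

The new flask starts from the same charges of both takers, so its early ratio should be 0.138. The end needs a correction. Taking the summer percentages for the new flask, partner loses a larger part of its charge than capture agent, so mean capture agent over mean partner stands above the ratio of the charges. That lifts the end ratio to 0.165, and target stays ahead.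

The forecast gives 0.14 early, 0.165 at the end and target in the lead, on the grounds of “just a kinetic partition of one intermediate”.

The new flask gives 0.147 and 0.160, with 76.1% target against 12.2% trapped intermediate. Starting material, the limiting reagent, stands at 0% after 40.0 h. The end ratio of the new flask, with partner and capture agent each taken as the mean of charge and remainder, returns a factor of 0.549.

    starting material + free catalyst → free catalyst + open intermediate (k = 44.0 M⁻¹ min⁻¹)
    second catalyst + open intermediate ⇌ catalyst intermediate (K = 16.0 M⁻¹, k = 1500 M⁻¹ min⁻¹)
    partner + catalyst intermediate → second catalyst + target (k = 740 M⁻¹ min⁻¹)
    open intermediate + capture agent → trapped intermediate (k = 2.30 M⁻¹ min⁻¹)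
    open intermediate → side product (k = 0.0260 min⁻¹)
    free catalyst + added ligand ⇌ idle complex, settled at all times (K = 540 M⁻¹)

At the charges, open intermediate enters capture agent at 0.0345 min⁻¹ and second catalyst at 0.750 min⁻¹, while catalyst intermediate goes on to target at 44.4 min⁻¹ and falls back at 93.8 min⁻¹. The net flow to target at the charges is thus 0.241 min⁻¹, which puts capture over target at 0.143 there, with second catalyst in the denominator. Scaled to 8.5 × 10⁻⁴ M of second catalyst, the summer factor becomes 0.324 for the neighbour flask. With the 31% of partner and 70% of capture agent left in that neighbour flask, this factor gives 0.106, and its simulated end ratio is 0.107.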